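**Retrosynthetic overview**
1. The target is a (2S)-5,7-dihydroxy-8-prenylflavanone carrying a 2,2-dimethylchroman (rings B and D) at C2. It is traced back through desilylation, C4 alcohol oxidation and C4–OMe/OH exchange to a 4-methoxyflavan.
2. The strategy rests on ring C: O1–C8a–C4a–C4 is the oxa-diene of a ring A salicylaldehyde (as its O-methyl oxocarbenium/ortho-quinone methide), and C2–C3 is the vinyl group of a ring B styrene made electron-rich by the para oxygen of ring D. O1–C2 and C3–C4 are cut together as one asymmetric [4+2].
3. The aldehyde comes from 2,4,6-trihydroxybenzaldehyde: bis-silylation (regiochemistry fixed by symmetry), O-tert-prenylation of the remaining phenol, then aromatic Claisen rearrangement to the only free ortho carbon. This places the prenyl group at C8 and frees the O1 phenol without any regiochemical ambiguity.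
4. The styrene comes from Wittig methylenation of 2,2-dimethylchroman-6-carbaldehyde.
5. Ring order: rings A, B and D are bought; ring C is the only ring formed (step 6).

Key step: step 6

Assumption: which antipode of the chiral acid leads to 2S cannot be assigned in advance; "IDPi" below stands for the antipode that a first run shows to do so, and C4 of 12 is drawn cis although its configuration has no consequence.

Step 1
Reactants: 1 2,4,6-trihydroxybenzaldehyde
Product: 2 4,6-bis(tert-butyldimethylsilyloxy)-2-hydroxybenzaldehyde
Conditions: TBSCl (2.05 equiv), imidazole, CH2Cl2/DMF, 0 °C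
Reagents that add atoms: tert-butyldimethylsilyl chloride, CC(C)(C)[Si](C)(C)Cl
Why: Selective phenol silylation: the para hydroxyl and one of the two equivalent ortho hydroxyls react, while the last ortho hydroxyl is held in a hydrogen bond to the aldehyde and should react far more slowly.

Step 2
Reactants: 3 2-methylbut-3-en-2-ol
Product: 4 tert-butyl (2-methylbut-3-en-2-yl) carbonate
Conditions: n-BuLi, THF, −78 to 0 °C; Boc2O, 0 °C to rt
Reagents that add atoms: di-tert-butyl dicarbonate, CC(C)(C)OC(=O)OC(=O)OC(C)(C)C
Why: Acylation of the lithium alkoxide of a tertiary allylic alcohol with Boc2O is a standard way to the mixed carbonate (carbonate formation).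

Step 3
Reactants: 2 4,6-bis(tert-butyldimethylsilyloxy)-2-hydroxybenzaldehyde; 4 tert-butyl (2-methylbut-3-en-2-yl) carbonate
Product: 5 4,6-bis(tert-butyldimethylsilyloxy)-2-[(2-methylbut-3-en-2-yl)oxy]benzaldehyde
Conditions: Pd(PPh3)4 (5 mol%), 4 (1.5 equiv), THF, 0 °C, short reaction time
Reagents that add atoms: none
Why: Tsuji–Trost decarboxylative O-allylation: zerovalent palladium ionises 4 to the 1,1-dimethylallyl palladium cation and tert-butoxide, the latter deprotonates 2, and the phenoxide attacks the more substituted allyl terminus under kinetic control to give the tertiary ether.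

Step 4
Reactants: 5 4,6-bis(tert-butyldimethylsilyloxy)-2-[(2-methylbut-3-en-2-yl)oxy]benzaldehyde
Product: 7 4,6-bis(tert-butyldimethylsilyloxy)-2-hydroxy-3-prenylbenzaldehyde, via ortho-dienone 6 (not isolated)
Conditions: PhMe, 110 °C, sealed tube
Reagents that add atoms: none
Why: Aromatic Claisen rearrangement: the [3,3] shift can only reach the one hydrogen-bearing ortho carbon (the other carries the formyl group), the allyl inversion turns the 1,1-dimethylallyl ether into a prenyl group, and tautomerisation of dienone 6 restores the phenol next to it.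

Step 5
Reactants: 8 2,2-dimethylchroman-6-carbaldehyde
Product: 9 2,2-dimethyl-6-vinylchroman
Conditions: Ph3PCH3Br, KOtBu, THF, 0 °C to rt
Reagents that add atoms: methyltriphenylphosphonium bromide, C[P+](c1ccccc1)(c1ccccc1)c1ccccc1.[Br-]
Why: Wittig methylenation of an aromatic aldehyde with the unstabilised ylide is reliable, and the product is to be kept cold and acid-free because para-alkoxystyrenes polymerise.

Step 6
Reactants: 7 4,6-bis(tert-butyldimethylsilyloxy)-2-hydroxy-3-prenylbenzaldehyde; 9 2,2-dimethyl-6-vinylchroman
Product: 12 (2S,4S)-5,7-bis(tert-butyldimethylsilyloxy)-4-methoxy-8-prenyl-2-(2,2-dimethylchroman-6-yl)chroman, via dimethyl acetal 10 (not isolated), via O-methyl oxocarbenium ion 11 (not isolated)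
Conditions: HC(OMe)3 (1.5 equiv), IDPi (confined N-triflyl imidodiphosphorimidate of two 3,3'-diaryl-BINOL units, 5 mol%, whichever enantiomer leads to 2S), 5 Å MS, CHCl3, −40 °C, slow addition of 9 (1.5 equiv); Et3N quench at −40 °C
Reagents that add atoms: trimethyl orthoformate, COC(OC)OC
Why: Proposed new method: The acid and HC(OMe)3 turn 7 into acetal 10, loss of methanol gives cation 11 (an O-methyl oxocarbenium ion that is at the same time an O-protonated ortho-quinone methide) paired with the chiral imidodiphosphorimidate anion, and the CH2 terminus of styrene 9 attacks C4 while the phenol oxygen closes on the developing benzylic cation at C2, a strongly asynchronous inverse-demand oxa-[4+2] addition that forms C3–C4 and O1–C2 and returns the proton to the catalyst. The closest known reactions are the achiral acid-catalysed three-component chroman synthesis from salicylaldehydes, orthoformates and alkenes and the chiral phosphoric acid catalysed [4+2] additions of ortho-quinone methides to styrenes; confined imidodiphosphorimidates are known to steer other oxocarbenium–alkene additions through ion pairing, which is the ground for expecting transfer to this case. Ring C closes as a six-membered ring by capture of the C2 benzylic cation by O1 within a chair-like ion pair (exo capture of the cation), and since the only free phenol is the one beside the prenyl group the 8-prenyl pattern is fixed. C2 is set by the face of the styrene that the confined anion leaves open to C4 and O1, and C4 should follow as cis through the chair-like transition state with aryl and methoxy pseudo-equatorial; C4 is removed later. The step needs the vinyl group to react in preference to the prenyl alkene, which the para oxygen of ring D secures by making the styrene the better nucleophile and the C2 cation the better stabilised one, and it needs the acid neither to re-open C2–O1 nor to close the prenyl group onto O1, for which the low temperature, the buffering of the acid by methanol and orthoformate and the amine quench are chosen.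

Step 7
Reactants: 12 (2S,4S)-5,7-bis(tert-butyldimethylsilyloxy)-4-methoxy-8-prenyl-2-(2,2-dimethylchroman-6-yl)chroman
Product: 13 (2S)-5,7-bis(tert-butyldimethylsilyloxy)-8-prenyl-2-(2,2-dimethylchroman-6-yl)chroman-4-ol (mixture of C4 epimers)
Conditions: TsOH·H2O (5 mol%), THF/H2O 4:1, 0 °C to rt; NaHCO3 quench
Reagents that add atoms: water, O
Why: SN1 solvolysis of a benzylic ether: the C4–OMe bond ionises much more easily than C2–O1 because the C4 cation is stabilised by O1, O5 and O7 of ring A, the large excess of water captures it, and C2 should stay untouched while both C4 epimers are usable.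

Step 8
Reactants: 13 (2S)-5,7-bis(tert-butyldimethylsilyloxy)-8-prenyl-2-(2,2-dimethylchroman-6-yl)chroman-4-ol
Product: 14 (2S)-5,7-bis(tert-butyldimethylsilyloxy)-8-prenyl-2-(2,2-dimethylchroman-6-yl)chroman-4-one
Conditions: DMP (1.3 equiv), pyridine, CH2Cl2, 0 °C to rt
Reagents that add atoms: none
Why: Dess–Martin oxidation of a secondary benzylic alcohol removes the C4 stereocentre without touching the prenyl alkene, ring D or the silyl ethers, and the pyridine buffer should suppress acid-induced dehydration to the flav-3-ene.

Step 9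
Reactants: 14 (2S)-5,7-bis(tert-butyldimethylsilyloxy)-8-prenyl-2-(2,2-dimethylchroman-6-yl)chroman-4-one
Product: 15 euchrenone a16, (2S)-5,7-dihydroxy-8-prenyl-2-(2,2-dimethylchroman-6-yl)chroman-4-one
Conditions: TBAF (2.5 equiv), AcOH (3 equiv), THF, 0 °C
Reagents that add atoms: none
Why: Fluoride cleavage of aryl silyl ethers, with acetic acid keeping the medium non-basic so that the flavanone does not open to the chalcone by retro-oxa-Michael reaction, which would racemise C2.

**Compound list**
1 | 2,4,6-trihydroxybenzaldehyde | O=Cc1c(O)cc(O)cc1O | starting material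
2 | 4,6-bis(tert-butyldimethylsilyloxy)-2-hydroxybenzaldehyde | O=Cc1c(O)cc(O[Si](C)(C)C(C)(C)C)cc1O[Si](C)(C)C(C)(C)C | intermediate
3 | 2-methylbut-3-en-2-ol | CC(C)(O)C=C | starting material
4 | tert-butyl (2-methylbut-3-en-2-yl) carbonate | C=CC(C)(C)OC(=O)OC(C)(C)C | intermediate
5 | 4,6-bis(tert-butyldimethylsilyloxy)-2-[(2-methylbut-3-en-2-yl)oxy]benzaldehyde | O=Cc1c(OC(C)(C)C=C)cc(O[Si](C)(C)C(C)(C)C)cc1O[Si](C)(C)C(C)(C)C | intermediate
6 | 2,4-bis(tert-butyldimethylsilyloxy)-6-oxo-5-prenylcyclohexa-1,3-diene-1-carbaldehyde (Claisen dienone, racemic at C5, not isolated) | O=CC1=C(O[Si](C)(C)C(C)(C)C)C=C(O[Si](C)(C)C(C)(C)C)C(CC=C(C)C)C1=O | intermediate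
7 | 4,6-bis(tert-butyldimethylsilyloxy)-2-hydroxy-3-prenylbenzaldehyde | CC(C)=CCc1c(O)c(C=O)c(O[Si](C)(C)C(C)(C)C)cc1O[Si](C)(C)C(C)(C)C | intermediate
8 | 2,2-dimethylchroman-6-carbaldehyde | O=Cc1ccc2c(c1)CCC(C)(C)O2 | starting material
9 | 2,2-dimethyl-6-vinylchroman | C=Cc1ccc2c(c1)CCC(C)(C)O2 | intermediate
10 | dimethyl acetal of 7, 3,5-bis(tert-butyldimethylsilyloxy)-2-(dimethoxymethyl)-6-prenylphenol (not isolated) | COC(OC)c1c(O)c(CC=C(C)C)c(O[Si](C)(C)C(C)(C)C)cc1O[Si](C)(C)C(C)(C)C | intermediate
11 | O-methyl oxocarbenium ion of 7 (protonated O-methyl ortho-quinone methide, ion pair with the catalyst anion, not isolated) | C[O+]=Cc1c(O)c(CC=C(C)C)c(O[Si](C)(C)C(C)(C)C)cc1O[Si](C)(C)C(C)(C)C | intermediate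
12 | (2S,4S)-5,7-bis(tert-butyldimethylsilyloxy)-4-methoxy-8-prenyl-2-(2,2-dimethylchroman-6-yl)chroman (2,4-cis) | CC(C)=CCc1c(O[Si](C)(C)C(C)(C)C)cc(O[Si](C)(C)C(C)(C)C)c2c1O[C@H](c1ccc3c(c1)CCC(C)(C)O3)C[C@@H]2OC | intermediate
13 | (2S)-5,7-bis(tert-butyldimethylsilyloxy)-8-prenyl-2-(2,2-dimethylchroman-6-yl)chroman-4-ol (C4 epimers) | CC(C)=CCc1c(O[Si](C)(C)C(C)(C)C)cc(O[Si](C)(C)C(C)(C)C)c2c1O[C@H](c1ccc3c(c1)CCC(C)(C)O3)CC2O | intermediate
14 | (2S)-5,7-bis(tert-butyldimethylsilyloxy)-8-prenyl-2-(2,2-dimethylchroman-6-yl)chroman-4-one | CC(C)=CCc1c(O[Si](C)(C)C(C)(C)C)cc(O[Si](C)(C)C(C)(C)C)c2c1O[C@H](c1ccc3c(c1)CCC(C)(C)O3)CC2=O | intermediate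
15 | euchrenone a16, (2S)-5,7-dihydroxy-8-prenyl-2-(2,2-dimethylchroman-6-yl)chroman-4-one | CC(C)=CCc1c(O)cc(O)c2c1O[C@H](c1ccc3c(c1)CCC(C)(C)O3)CC2=O | target

**Step count**
Total steps: 9. Longest linear sequence: 7 (steps 1, 3, 4, 6, 7, 8, 9).

**Steps most likely to fail**

Step 6. The cation may add to the styrene with poor facial selectivity, giving low enantiomeric purity at C2. The acid may also oligomerise the styrene, and turnover may be slow because the ring A cation is strongly stabilised. The fallback sets out from 7 and 9 and comes back at 14. The same three-component coupling is run with an achiral acid (Sc(OTf)3, HC(OMe)3, CH2Cl2, 0 °C), a known reaction, and should give racemic cis-5,7-bis(tert-butyldimethylsilyloxy)-4-methoxy-8-prenyl-2-(2,2-dimethylchroman-6-yl)chroman F1. Hydrolysis as in step 7 should give racemic 5,7-bis(tert-butyldimethylsilyloxy)-8-prenyl-2-(2,2-dimethylchroman-6-yl)chroman-4-ol F2, and Dess–Martin oxidation racemic 5,7-bis(tert-butyldimethylsilyloxy)-8-prenyl-2-(2,2-dimethylchroman-6-yl)chroman-4-one F3. F3 is then resolved kinetically by Noyori asymmetric transfer hydrogenation (RuCl(p-cymene)[(R,R)-TsDPEN], HCO2H/Et3N), run somewhat past half conversion. By the usual sense of this catalyst family the 2R ketone should be reduced to (2R,4R)-5,7-bis(tert-butyldimethylsilyloxy)-8-prenyl-2-(2,2-dimethylchroman-6-yl)chroman-4-ol F4. The unreduced 2S ketone 14 is separated by chromatography and continues with step 9.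

Step 7. The C4 cation may lose H3 (dehydration to a flav-3-ene), may be captured by ring A of a second molecule (oligomerisation), or the aryl silyl ethers may be partly cleaved by the aqueous acid. The fallback sets out from 12 and comes back at 14, leaving out 13. Compound 12 is oxidised directly with DDQ in CH2Cl2/pH 7 buffer at 0 °C. Hydride abstraction from the electron-rich C4–H gives the O-methyl oxocarbenium ion, water adds, and methanol is lost to give the ketone (oxidative cleavage of an electron-rich benzylic methyl ether, a known reaction type). No new isolated compound arises.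

Step 3. Re-ionisation of the tertiary ether by zerovalent palladium may isomerise it to the linear O-prenyl ether, which would give the wrong Claisen product, or the chelated phenol may be allylated only sluggishly. The fallback sets out from 2 and comes back at 5. Copper-catalysed O-propargylation of 2 with 3-chloro-3-methylbut-1-yne (CuCl2·2H2O cat., DBU, MeCN, 0 °C) should give 4,6-bis(tert-butyldimethylsilyloxy)-2-[(2-methylbut-3-yn-2-yl)oxy]benzaldehyde F5. Semi-hydrogenation over Lindlar catalyst (Pd/CaCO3 poisoned with Pb(OAc)2, quinoline, H2, EtOAc) then gives 5 for step 4.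

**Further compounds**
F1 | step 6 | racemic cis-5,7-bis(tert-butyldimethylsilyloxy)-4-methoxy-8-prenyl-2-(2,2-dimethylchroman-6-yl)chroman (racemate, written without descriptors) | CC(C)=CCc1c(O[Si](C)(C)C(C)(C)C)cc(O[Si](C)(C)C(C)(C)C)c2c1OC(c1ccc3c(c1)CCC(C)(C)O3)CC2OC
F2 | step 6 | racemic 5,7-bis(tert-butyldimethylsilyloxy)-8-prenyl-2-(2,2-dimethylchroman-6-yl)chroman-4-ol (racemate, written without descriptors) | CC(C)=CCc1c(O[Si](C)(C)C(C)(C)C)cc(O[Si](C)(C)C(C)(C)C)c2c1OC(c1ccc3c(c1)CCC(C)(C)O3)CC2O
F3 | step 6 | racemic 5,7-bis(tert-butyldimethylsilyloxy)-8-prenyl-2-(2,2-dimethylchroman-6-yl)chroman-4-one (racemate, written without descriptors) | CC(C)=CCc1c(O[Si](C)(C)C(C)(C)C)cc(O[Si](C)(C)C(C)(C)C)c2c1OC(c1ccc3c(c1)CCC(C)(C)O3)CC2=O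
F4 | step 6 | (2R,4R)-5,7-bis(tert-butyldimethylsilyloxy)-8-prenyl-2-(2,2-dimethylchroman-6-yl)chroman-4-ol | CC(C)=CCc1c(O[Si](C)(C)C(C)(C)C)cc(O[Si](C)(C)C(C)(C)C)c2c1O[C@@H](c1ccc3c(c1)CCC(C)(C)O3)C[C@H]2O
F0 | step 7 | none | none
F5 | step 3 | 4,6-bis(tert-butyldimethylsilyloxy)-2-[(2-methylbut-3-yn-2-yl)oxy]benzaldehyde | O=Cc1c(OC(C)(C)C#C)cc(O[Si](C)(C)C(C)(C)C)cc1O[Si](C)(C)C(C)(C)C
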